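If a slow feed merely delays its parcels, north-west is a late summer run; if it thins the substrate and slows the rate, north-west is a batch running somewhat slower. Two chemists hold these views about the flasks below.

| flask | substrate | partner | free catalyst | remark | time |
|---|---|---|---|---|---|
| summer | 0.10 M | 0.13 M | 0.20 mM | run made earlier |  |
| autumn | 0.10 M | 0.065 M | 0.20 mM | run made earlier |  |
| dawn | 0.10 M | 0.098 M | 0.20 mM | run made earlier |  |
| north-west | 0.10 M (fed, over 10 min) | 0.130 M | 0.20 mM | all else is in the flask from the start; the feed brings no volume worth counting | 15 min |
| south-west | 0.10 M | 0.130 M | 0.20 mM | everything together at the start | 15 min |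
| east | 0.10 M | 0.130 M (fed, over 10 min) | 0.20 mM | all else is in the flask from the start; the feed brings no volume worth counting | 15 min |

| run | time / min | product / % |
|---|---|---|
| summer | 0.667 | 4.3 |
| summer | 1.33 | 12.8 |
| summer | 2.00 | 21.5 |
| summer | 3.00 | 37.3 |
| summer | 5.00 | 58.6 |
| summer | 10.0 | 84.6 |
| autumn | 3.00 | 20.8 |
| autumn | 6.00 | 41.6 |
| autumn | 10.0 | 53.0 |
| autumn | 12.0 | 56.3 |
| autumn | 15.0 | 58.4 |
| autumn | 20.0 | 62.7 |
| dawn | 3.00 | 29.4 |
| dawn | 6.00 | 54.5 |
| dawn | 10.0 | 72.3 |
| dawn | 12.0 | 78.0 |
| dawn | 15.0 | 82.7 |
| dawn | 20.0 | 88.3 |

(each reading ± 1 percentage point)

- the flask with the highest amount of product, in percent of the substrate charged ("all alike" if they lie within 1.5 percentage points) (north-west / south-west / east / all alike)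
- final product, as a percentage of the substrate charged, in north-west
- final product, as a percentage of the substrate charged, in south-west
- final product, as a percentage of the substrate charged, in east



The delay chemist works in logarithms of the unreacted share, one minus product. In the summer run that logarithm falls by 0.208 min⁻¹ between 3.00 min and 5.00 min, then by 0.198 min⁻¹ up to 10.0 min. She takes the later figure as the tail constant, the fall per minute of the logarithm of the unreacted share, a slope read off the summer readings. So a parcel's unreacted share depends on its age. In north-west the first parcel, aged 15 min, keeps 5.13%, and the last, aged 5.00 min, keeps 37.2%. Averaged along the feed, that leaves 16.2%, so she commits to 83.8% product. South-west, the summer run carried on, gets 94.3%.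

The rate chemist made the forecast: 90% in north-west, 95% in south-west, 87% in east, with south-west highest. For north-west he says “well below saturation, so it loses rate and reaches about 90%”. On north-west the two part by 6.2 percentage points.

The flasks give 82.5% in north-west, 94.2% in south-west and 88.4% in east, so south-west leads, and the delay figure lies closer on north-west. At 15.0 min north-west holds 1.56% substrate and 15.9% open intermediate. The rate view keeps the flasks with substrate in from the start, south-west and east, where the forecast stood within its tolerance. Read with the tail constant, the remainders of north-west and south-west lie 5.58 min of ageing apart, against a mean parcel wait of 5.00 min.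

    substrate + free catalyst → free catalyst + open intermediate (k = 52.0 M⁻¹ s⁻¹)
    free catalyst + open intermediate ⇌ catalyst intermediate (K = 14.0 M⁻¹, k = 110 M⁻¹ s⁻¹)
    partner + catalyst intermediate → free catalyst + product (k = 40.0 M⁻¹ s⁻¹)

A neighbour of north-west has 3.4 × 10⁻⁴ M of free catalyst. Assuming the tail constant scales with the catalyst, it becomes 0.336 min⁻¹, and the same average gives 94.7% product; the computed flask gives 93.9%.

The earlier runs and the new flask come from a simulation for substances that don't exist, and the scatter is random.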